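Rings A and B are disconnected together through C9–C10 and C4–C5. The key step exploits the contiguous C9–C10–C5 row of the cis-decalin: C9 is β to the C7 carbonyl and C5 is bridged by C4 to the C3 carbonyl, so a silylium catalyst with a chiral counteranion can fold acyclic trienone 20 (C7 enone with Z C8=C9, Z C5=C10 alkene, terminal C3 TBS enol ether) into decalin 21 in one operation, closing both rings, setting C5, C9 and C10, and leaving C3 as a ketone and C7 as a regiodefined silyl enol ether. The latter is then used to set C8 and C7 through an exo-methylene enone.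

Key step: step 14

Remark: ring atoms carry clerodane-type labels (C3 ring-A carbonyl carbon, C4 its neighbour next to C5, C5 methyl-bearing fusion carbon, C7 acetoxy carbon, C9 quaternary, C10 fusion CH, C11–C15 side chain); α is the ring-B face of H-10 and the C5 methyl, β the face of the C5–C4 and C10–C1 bonds; half-ester 9 is taken as a commercial single enantiomer.

Step 1
Reactants: 1 methyl 4-oxopentanoate (methyl levulinate)
Product: 2 methyl 4-[(tert-butyldimethylsilyl)oxy]pent-4-enoate
Conditions: LDA, THF, −78 °C; TBSCl, DMPU, −78 → 0 °C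
Reagents that add atoms: tert-butyldimethylsilyl chloride, CC(C)(C)[Si](C)(C)Cl
Why: Kinetic enolization removes a proton from the ketone methyl group (least hindered, more acidic than the ester α-CH2) and O-silylation traps the terminal enolate as the TBS enol ether that later serves as the C3/C4 terminator.

Step 2
Reactants: 2 methyl 4-[(tert-butyldimethylsilyl)oxy]pent-4-enoate
Product: 3 4-[(tert-butyldimethylsilyl)oxy]pent-4-enal
Conditions: DIBAL-H (1.05 equiv), CH2Cl2, −78 °C; Rochelle salt
Reagents that add atoms: none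
Why: Partial DIBAL-H reduction of a methyl ester stops at the aldehyde at −78 °C because the aluminium hemiacetal survives until work-up, and the silyl enol ether is inert to hydride.

Step 3
Reactants: 3 4-[(tert-butyldimethylsilyl)oxy]pent-4-enal, 4 methyl 2-[bis(2,2,2-trifluoroethoxy)phosphoryl]propanoate
Product: 5 methyl (2Z)-6-[(tert-butyldimethylsilyl)oxy]-2-methylhepta-2,6-dienoate
Conditions: KHMDS, 18-crown-6, THF, −78 °C
Reagents that add atoms: none
Why: Still–Gennari olefination, in which the trifluoroethyl phosphonate eliminates from the kinetic adduct under dissociating conditions, should give the Z-trisubstituted enoate, so the future C6 and C1 are cis across C5=C10.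

Step 4
Reactants: 5 methyl (2Z)-6-[(tert-butyldimethylsilyl)oxy]-2-methylhepta-2,6-dienoate
Product: 6 (2Z)-6-[(tert-butyldimethylsilyl)oxy]-2-methylhepta-2,6-dien-1-ol
Conditions: DIBAL-H (2.2 equiv), CH2Cl2, −78 °C
Reagents that add atoms: none
Why: DIBAL-H reduces the conjugated ester to the allylic alcohol by two 1,2-hydride additions without touching the alkene geometry or the enol ether.

Step 5
Reactants: 6 (2Z)-6-[(tert-butyldimethylsilyl)oxy]-2-methylhepta-2,6-dien-1-ol
Product: 8 tert-butyl{[(5Z)-7-chloro-6-methylhepta-1,5-dien-2-yl]oxy}dimethylsilane, via allylic mesylate 7 (not isolated)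
Conditions: MsCl, LiCl, 2,4,6-collidine, DMF, 0 °C
Reagents that add atoms: lithium chloride, [Li+].[Cl-]
Why: In this Collington–Meyers chlorination the primary allylic mesylate is displaced by chloride in an SN2 reaction under collidine buffering, which keeps the Z geometry (as in nerol to neryl chloride) and the acid-labile enol ether.

Step 6
Reactants: 9 (3R)-5-methoxy-3-methyl-5-oxopentanoic acid
Product: 10 methyl (3R)-5-hydroxy-3-methylpentanoate
Conditions: BH3·SMe2, THF, 0 °C → rt; MeOH
Reagents that add atoms: none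
Why: Borane reduces the carboxylic acid through its acyloxyborane much faster than the methyl ester, and the C13 stereocentre, which comes with the starting material, is not involved.

Step 7
Reactants: 10 methyl (3R)-5-hydroxy-3-methylpentanoate
Product: 11 methyl (3S)-5-iodo-3-methylpentanoate
Conditions: I2, PPh3, imidazole, CH2Cl2, 0 °C → rt
Reagents that add atoms: iodine, II
Why: Appel-type iodination converts the primary alcohol into the iodide by SN2 displacement of the oxyphosphonium group (the descriptor changes only through CIP priorities).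

Step 8
Reactants: 12 ethyl 2-methyl-3-oxobutanoate
Product: 13 ethyl (2Z)-2-methyl-3-{[(trifluoromethyl)sulfonyl]oxy}but-2-enoate
Conditions: NaH, Et2O, 0 °C; Tf2O, −78 → 0 °C
Reagents that add atoms: trifluoromethanesulfonic anhydride, FC(F)(F)S(=O)(=O)OS(=O)(=O)C(F)(F)F
Why: The sodium enolate of the β-keto ester is chelated in the Z form, so O-triflation should give the Z enol triflate with the triflate cis to the ester.

Step 9
Reactants: 13 ethyl (2Z)-2-methyl-3-{[(trifluoromethyl)sulfonyl]oxy}but-2-enoate
Product: 14 (2Z)-4-hydroxy-3-methylbut-2-en-2-yl trifluoromethanesulfonate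
Conditions: DIBAL-H (2.2 equiv), CH2Cl2, −78 °C
Reagents that add atoms: none
Why: DIBAL-H reduces the ester to the allylic alcohol at −78 °C, where an alkenyl triflate is stable, so C7 reaches the alcohol level and stays differentiated from the C15 ester introduced next.

Step 10
Reactants: 11 methyl (3S)-5-iodo-3-methylpentanoate, 14 (2Z)-4-hydroxy-3-methylbut-2-en-2-yl trifluoromethanesulfonate
Product: 16 methyl (3R,6Z)-8-hydroxy-3,6,7-trimethyloct-6-enoate, via alkylzinc iodide 15 (not isolated)
Conditions: 11, Zn dust, LiCl, THF, 40 °C; then 14, Pd(OAc)2 (2 mol%), SPhos (4 mol%), THF, 25 °C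
Reagents that add atoms: none
Why: Zinc insertion gives an ester-tolerant primary alkylzinc that undergoes Negishi coupling with the alkenyl triflate with retention of geometry, so the chain carbon C11 ends up cis to C7 on the tetrasubstituted alkene.

Step 11
Reactants: 16 methyl (3R,6Z)-8-hydroxy-3,6,7-trimethyloct-6-enoate
Product: 17 methyl (3R,6Z)-3,6,7-trimethyl-8-oxooct-6-enoate
Conditions: MnO2, CH2Cl2, rt
Reagents that add atoms: none
Why: Activated MnO2 oxidizes the allylic alcohol selectively to the enal under neutral conditions that should not isomerize the tetrasubstituted alkene.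

Step 12
Reactants: 8 tert-butyl{[(5Z)-7-chloro-6-methylhepta-1,5-dien-2-yl]oxy}dimethylsilane, 17 methyl (3R,6Z)-3,6,7-trimethyl-8-oxooct-6-enoate
Product: 19 methyl (3R,6Z,10Z)-14-[(tert-butyldimethylsilyl)oxy]-8-hydroxy-3,6,7,10-tetramethylpentadeca-6,10,14-trienoate (both carbinol epimers), via allylbarium chloride 18 (not isolated)
Conditions: activated Ba (BaI2, lithium biphenylide), THF, −78 °C; then 17, −78 °C
Reagents that add atoms: none
Why: In the Yamamoto allylbarium addition the allylic barium reagent formed at −78 °C adds to the aldehyde through its α carbon with retention of the Z alkene and much faster than to an ester, which gives the linear skipped dienol, the carbinol forming as both epimers that converge in step 13.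

Step 13
Reactants: 19 methyl (3R,6Z,10Z)-14-[(tert-butyldimethylsilyl)oxy]-8-hydroxy-3,6,7,10-tetramethylpentadeca-6,10,14-trienoate
Product: 20 methyl (3R,6Z,10Z)-14-[(tert-butyldimethylsilyl)oxy]-3,6,7,10-tetramethyl-8-oxopentadeca-6,10,14-trienoate
Conditions: Dess–Martin periodinane, NaHCO3, CH2Cl2, 0 °C
Reagents that add atoms: none
Why: Buffered Dess–Martin oxidation of the secondary allylic alcohol is fast and neutral, so the β,γ-alkene should not move into conjugation and the silyl enol ether should not hydrolyse.

Step 14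
Reactants: 20 methyl (3R,6Z,10Z)-14-[(tert-butyldimethylsilyl)oxy]-3,6,7,10-tetramethyl-8-oxopentadeca-6,10,14-trienoate
Product: 21 cis-decalin with C3 ketone, C7=C8 TBS enol ether, 5α-CH3, 10α-H, 9β-CH3 and 9α-[(3R)-5-methoxy-3-methyl-5-oxopentyl] chain
Conditions: chiral imidodiphosphorimidate acid (3 mol%, enantiomer chosen by screening), tert-butyldimethyl(2-methylallyl)silane (6 mol%), toluene, −60 °C, 0.02 M
Reagents that add atoms: none
Why: Proposed new method: the TBS-silylium/chiral-anion pair silylates the C7 carbonyl to a 1-silyloxyallyl cation, C10 of the Z alkene bonds to C9, C4 of the enol ether captures the tertiary C5 cation on the opposite face, and the C3 silyloxycarbenium ion passes its TBS group to the carbonyl of the next substrate molecule, so the silylium carrier is regenerated and C7 ends as a TBS enol ether; the nearest established reaction types are cation–olefin polycyclizations started by Lewis-acid-activated enones and stopped by enol ethers, and Mukaiyama–Michael additions under silylium catalysis with chiral counteranions. Ring B closes 6-endo (C8=C9 and C5=C10 both end up in the ring) through a chair-like array, and ring A closes 6-endo at the enol ether (C3=C4 in the ring) as a second chair. C5 and C10: because C1 and C6 are cis on the alkene and the two new bonds form on opposite faces, C1 becomes axial and C4 equatorial on ring B and the ring fusion is cis. C9: C11, cis to C7 on the enone, is forced pseudoaxial and anti to the C10–C1 bond in the chair, which fixes C9 relative to C10. The step needs enantioface selection, which only the chiral anion can supply (C13 is too remote to help, but it makes the wrong-sense product a separable diastereomer), and chair over boat closure, which the two Z geometries and the six-membered array should secure; using the same silyl group on the enol ether and the catalyst keeps the silyl transfer degenerate.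

Step 15
Reactants: 21 cis-decalin C3 ketone C7 TBS enol ether
Product: 24 3,7-diketone with C8 exocyclic methylene (8(17)-ene), 5α-CH3, 10α-H, 9β-CH3, 9α chain as methyl ester, via C8 phenylselenide 22 (not isolated), via selenoxide 23 (not isolated)
Conditions: PhSeCl, CH2Cl2, −78 °C; then 30% H2O2, pyridine, 0 °C → rt
Reagents that add atoms: none
Why: Electrophilic selenenylation of the regiodefined silyl enol ether at C8 and selenoxide syn elimination can only use the hydrogens of the C8 methyl group because C9 is quaternary, so the exo-methylene enone must form, which lets C7 and C8 be set by addition reactions instead of a C8 protonation whose outcome is conformation-dependent.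

Step 16
Reactants: 24 3,7-diketone with C8 exocyclic methylene
Product: 25 C3 1,3-dioxolane of 24
Conditions: 1,2-bis(trimethylsilyloxy)ethane, TMSOTf (5 mol%), CH2Cl2, −78 → −20 °C
Reagents that add atoms: 1,2-bis(trimethylsilyloxy)ethane, C[Si](C)(C)OCCO[Si](C)(C)C
Why: Noyori ketalization is selective for the unhindered saturated C3 ketone over the hindered cross-conjugated C7 enone, which protects C3 from the reduction that follows.

Step 17
Reactants: 25 C3 dioxolane C7 enone
Product: 26 7α-hydroxy-8(17)-ene C3 dioxolane methyl ester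
Conditions: NaBH4, CeCl3·7H2O, MeOH, −78 → −20 °C
Reagents that add atoms: none
Why: In this Luche 1,2-reduction the cis-decalin with a saturated ring A should sit in the conformer with C9 equatorial on ring A, where the C5 methyl and C11 are syn-axial on the α face of ring B and both 1,3 to C7, so hydride should add from the β face and give the 7α alcohol.

Step 18
Reactants: 26 7α-hydroxy-8(17)-ene C3 dioxolane methyl ester
Product: 27 7α-hydroxy-8β-methyl C3 dioxolane methyl ester
Conditions: H2 (1 atm), [Ir(cod)(PCy3)(py)]PF6 (5 mol%), CH2Cl2, rt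
Reagents that add atoms: none
Why: Hydroxyl-directed hydrogenation with Crabtree's catalyst delivers H2 to the alkene face syn to the allylic 7α-OH, so H-8 should be α and the C8 methyl β, cis to the C9 methyl as in the target.

Step 19
Reactants: 27 7α-hydroxy-8β-methyl C3 dioxolane methyl ester
Product: 28 7α-hydroxy-8β-methyl C3 dioxolane C15 carboxylic acid
Conditions: LiOH·H2O, THF/MeOH/H2O, rt; then dilute HCl to pH 4, 0 °C
Reagents that add atoms: lithium hydroxide, [Li+].[OH-]
Why: Saponification is placed here because the molecule holds no base-sensitive group yet (ketal and secondary alcohol only), which removes the need for a selective ester cleavage at the end.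

Step 20
Reactants: 28 7α-hydroxy-8β-methyl C3 dioxolane C15 carboxylic acid
Product: 30 7α-acetoxy-3-oxo C15 acid (8β-CH3, 9β-CH3, 5α-CH3, 10α-H), via acetate ketal 29 (not isolated)
Conditions: Ac2O, DMAP, pyridine, CH2Cl2, rt; then 1 M HCl, THF, rt
Reagents that add atoms: acetic anhydride, CC(=O)OC(C)=O; water, O
Why: DMAP-catalysed acetylation esterifies the hindered 7α-OH, and dilute aqueous acid then hydrolyses the dioxolane and the mixed anhydride at C15 while leaving the secondary acetate.

Step 21
Reactants: 30 7α-acetoxy-3-oxo C15 acid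
Product: 33 7α-acetoxy-2-[(tert-butyldimethylsilyl)oxy]-3-oxo C15 acid (C2 epimers), via bis-silyl enol ether 31 (not isolated), via silyloxy ketone silyl ester 32 (not isolated)
Conditions: TBSOTf (2.5 equiv), Et3N, CH2Cl2, −78 → 0 °C; DMDO, acetone, −40 → 0 °C; aq. NaHCO3, then pH 4
Reagents that add atoms: tert-butyldimethylsilyl trifluoromethanesulfonate, CC(C)(C)[Si](C)(C)OS(=O)(=O)C(F)(F)F; dimethyldioxirane, CC1(C)OO1
Why: In this Rubottom oxidation soft enolization should give the Δ2 silyl enol ether on the side away from the quaternary C5 (C4 is a neopentyl position), and epoxidation with silyl migration gives the 2-silyloxy ketone, whose C2 configuration is irrelevant because C2 becomes sp2.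

Step 22
Reactants: 33 7α-acetoxy-2-[(tert-butyldimethylsilyl)oxy]-3-oxo C15 acid
Product: 36 7α-acetoxy-2-[(tert-butyldimethylsilyl)oxy]-4-methylene-3-oxo C15 acid, via Mannich base 34 (not isolated), via amine N-oxide 35 (not isolated)
Conditions: LiHMDS (2.3 equiv), THF, −78 → −40 °C; Me2N=CH2+ I−, −78 → 0 °C; then mCPBA, CH2Cl2, 0 °C → rt
Reagents that add atoms: N,N-dimethylmethyleneiminium iodide (Eschenmoser's salt), C[N+](C)=C.[I-]
Why: With C2 blocked by the bulky silyloxy group the ketone should enolize at C4, the enolate is aminomethylated in a Mannich reaction, and Cope elimination of the β-amino ketone N-oxide gives the exo-methylene group, the silazide base being too weak to enolize the acetate.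

Step 23
Reactants: 36 7α-acetoxy-2-[(tert-butyldimethylsilyl)oxy]-4-methylene-3-oxo C15 acid
Product: 37 7α-acetoxy-2-hydroxy-4-methylene-3-oxo C15 acid (α-ketol, C2 epimers)
Conditions: HF·pyridine, THF, 0 °C → rt
Reagents that add atoms: none
Why: HF·pyridine cleaves the secondary TBS ether by fluoride attack at silicon under buffered, non-nucleophilic conditions that the α-methylene ketone, acetate and acid should tolerate.

Step 24
Reactants: 37 7α-acetoxy-2-hydroxy-4-methylene-3-oxo C15 acid
Product: 38 (5S,7S,8S,9R,10R,13R)-7-acetoxy-2-hydroxy-3-oxo-cis-cleroda-1,4(18)-dien-15-oic acid (target)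
Conditions: Dess–Martin periodinane, NaHCO3, CH2Cl2, 0 °C
Reagents that add atoms: none
Why: Dess–Martin oxidation of the α-ketol gives the 2,3-dione, which can enolize only toward C1 because C4 is sp2, so the diosphenol of the target should form under neutral conditions.

Compound list
1 | methyl 4-oxopentanoate (methyl levulinate) | CC(=O)CCC(=O)OC | starting material
2 | methyl 4-[(tert-butyldimethylsilyl)oxy]pent-4-enoate | C=C(O[Si](C)(C)C(C)(C)C)CCC(=O)OC | intermediate
3 | 4-[(tert-butyldimethylsilyl)oxy]pent-4-enal | C=C(O[Si](C)(C)C(C)(C)C)CCC=O | intermediate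
4 | methyl 2-[bis(2,2,2-trifluoroethoxy)phosphoryl]propanoate | COC(=O)C(C)P(=O)(OCC(F)(F)F)OCC(F)(F)F | starting material
5 | methyl (2Z)-6-[(tert-butyldimethylsilyl)oxy]-2-methylhepta-2,6-dienoate | C=C(O[Si](C)(C)C(C)(C)C)CC/C=C(C)\C(=O)OC | intermediate
6 | (2Z)-6-[(tert-butyldimethylsilyl)oxy]-2-methylhepta-2,6-dien-1-ol | C=C(O[Si](C)(C)C(C)(C)C)CC/C=C(C)\CO | intermediate
7 | (2Z)-6-[(tert-butyldimethylsilyl)oxy]-2-methylhepta-2,6-dien-1-yl methanesulfonate | C=C(O[Si](C)(C)C(C)(C)C)CC/C=C(C)\COS(C)(=O)=O | intermediate (not isolated)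
8 | tert-butyl{[(5Z)-7-chloro-6-methylhepta-1,5-dien-2-yl]oxy}dimethylsilane | C=C(O[Si](C)(C)C(C)(C)C)CC/C=C(C)\CCl | intermediate
9 | (3R)-5-methoxy-3-methyl-5-oxopentanoic acid [(R)-monomethyl 3-methylglutarate] | OC(=O)C[C@@H](C)CC(=O)OC | starting material
10 | methyl (3R)-5-hydroxy-3-methylpentanoate | OCC[C@@H](C)CC(=O)OC | intermediate
11 | methyl (3S)-5-iodo-3-methylpentanoate | ICC[C@@H](C)CC(=O)OC | intermediate
12 | ethyl 2-methyl-3-oxobutanoate (ethyl 2-methylacetoacetate) | CCOC(=O)C(C)C(C)=O | starting material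
13 | ethyl (2Z)-2-methyl-3-{[(trifluoromethyl)sulfonyl]oxy}but-2-enoate | CCOC(=O)/C(C)=C(C)\OS(=O)(=O)C(F)(F)F | intermediate
14 | (2Z)-4-hydroxy-3-methylbut-2-en-2-yl trifluoromethanesulfonate | OC/C(C)=C(C)\OS(=O)(=O)C(F)(F)F | intermediate
15 | [(3S)-5-methoxy-3-methyl-5-oxopentyl]zinc iodide | I[Zn]CC[C@@H](C)CC(=O)OC | intermediate (not isolated)
16 | methyl (3R,6Z)-8-hydroxy-3,6,7-trimethyloct-6-enoate | OC/C(C)=C(C)\CC[C@@H](C)CC(=O)OC | intermediate
17 | methyl (3R,6Z)-3,6,7-trimethyl-8-oxooct-6-enoate | O=C/C(C)=C(C)\CC[C@@H](C)CC(=O)OC | intermediate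
18 | [(2Z)-6-[(tert-butyldimethylsilyl)oxy]-2-methylhepta-2,6-dien-1-yl]barium chloride | C=C(O[Si](C)(C)C(C)(C)C)CC/C=C(C)\C[Ba]Cl | intermediate (not isolated)
19 | methyl (3R,6Z,10Z)-14-[(tert-butyldimethylsilyl)oxy]-8-hydroxy-3,6,7,10-tetramethylpentadeca-6,10,14-trienoate, both carbinol (ring label C7) epimers | C=C(O[Si](C)(C)C(C)(C)C)CC/C=C(C)\CC(O)/C(C)=C(C)\CC[C@@H](C)CC(=O)OC | intermediate
20 | methyl (3R,6Z,10Z)-14-[(tert-butyldimethylsilyl)oxy]-3,6,7,10-tetramethyl-8-oxopentadeca-6,10,14-trienoate (key-step precursor) | C=C(O[Si](C)(C)C(C)(C)C)CC/C=C(C)\CC(=O)/C(C)=C(C)\CC[C@@H](C)CC(=O)OC | intermediate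
21 | cis-decalin: C3 ketone, C7=C8 TBS enol ether, 5α-CH3, 10α-H, 9β-CH3, 9α-[(3R)-5-methoxy-3-methyl-5-oxopentyl] (key-step product) | C1C(=O)CC[C@@H]2[C@@](C)(CC[C@@H](C)CC(=O)OC)C(C)=C(O[Si](C)(C)C(C)(C)C)C[C@]12C | intermediate
22 | 3,7-diketone with 8-methyl-8-(phenylselanyl), C8 epimers | C1C(=O)CC[C@@H]2[C@@](C)(CC[C@@H](C)CC(=O)OC)C(C)([Se]c3ccccc3)C(=O)C[C@]12C | intermediate (not isolated)
23 | selenoxide of 22 | C1C(=O)CC[C@@H]2[C@@](C)(CC[C@@H](C)CC(=O)OC)C(C)([Se](=O)c3ccccc3)C(=O)C[C@]12C | intermediate (not isolated)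
24 | 3,7-diketone with C8 exocyclic methylene, methyl ester | C1C(=O)CC[C@@H]2[C@@](C)(CC[C@@H](C)CC(=O)OC)C(=C)C(=O)C[C@]12C | intermediate
25 | C3 1,3-dioxolane of 24 | C1C2(OCCO2)CC[C@@H]3[C@@](C)(CC[C@@H](C)CC(=O)OC)C(=C)C(=O)C[C@]13C | intermediate
26 | 7α-hydroxy-8(17)-ene C3 dioxolane methyl ester | C1C2(OCCO2)CC[C@@H]3[C@@](C)(CC[C@@H](C)CC(=O)OC)C(=C)[C@@H](O)C[C@]13C | intermediate
27 | 7α-hydroxy-8β-methyl C3 dioxolane methyl ester | C1C2(OCCO2)CC[C@@H]3[C@@](C)(CC[C@@H](C)CC(=O)OC)[C@H](C)[C@@H](O)C[C@]13C | intermediate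
28 | 7α-hydroxy-8β-methyl C3 dioxolane C15 acid | C1C2(OCCO2)CC[C@@H]3[C@@](C)(CC[C@@H](C)CC(=O)O)[C@H](C)[C@@H](O)C[C@]13C | intermediate
29 | 7α-acetoxy-8β-methyl C3 dioxolane C15 acid | C1C2(OCCO2)CC[C@@H]3[C@@](C)(CC[C@@H](C)CC(=O)O)[C@H](C)[C@@H](OC(C)=O)C[C@]13C | intermediate (not isolated)
30 | 7α-acetoxy-3-oxo C15 acid | C1C(=O)CC[C@@H]2[C@@](C)(CC[C@@H](C)CC(=O)O)[C@H](C)[C@@H](OC(C)=O)C[C@]12C | intermediate
31 | Δ2 TBS enol ether TBS ester of 30 | C1C(O[Si](C)(C)C(C)(C)C)=CC[C@@H]2[C@@](C)(CC[C@@H](C)CC(=O)O[Si](C)(C)C(C)(C)C)[C@H](C)[C@@H](OC(C)=O)C[C@]12C | intermediate (not isolated)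
32 | 2-(TBS-oxy)-3-ketone TBS ester | C1C(=O)C(O[Si](C)(C)C(C)(C)C)C[C@@H]2[C@@](C)(CC[C@@H](C)CC(=O)O[Si](C)(C)C(C)(C)C)[C@H](C)[C@@H](OC(C)=O)C[C@]12C | intermediate (not isolated)
33 | 7α-acetoxy-2-[(tert-butyldimethylsilyl)oxy]-3-oxo C15 acid, C2 epimers | C1C(=O)C(O[Si](C)(C)C(C)(C)C)C[C@@H]2[C@@](C)(CC[C@@H](C)CC(=O)O)[C@H](C)[C@@H](OC(C)=O)C[C@]12C | intermediate
34 | C4-(dimethylaminomethyl) derivative of 33 | CN(C)CC1C(=O)C(O[Si](C)(C)C(C)(C)C)C[C@@H]2[C@@](C)(CC[C@@H](C)CC(=O)O)[C@H](C)[C@@H](OC(C)=O)C[C@]12C | intermediate (not isolated)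
35 | N-oxide of 34 | C[N+](C)([O-])CC1C(=O)C(O[Si](C)(C)C(C)(C)C)C[C@@H]2[C@@](C)(CC[C@@H](C)CC(=O)O)[C@H](C)[C@@H](OC(C)=O)C[C@]12C | intermediate (not isolated)
36 | 7α-acetoxy-2-[(tert-butyldimethylsilyl)oxy]-4-methylene-3-oxo C15 acid | C=C1C(=O)C(O[Si](C)(C)C(C)(C)C)C[C@@H]2[C@@](C)(CC[C@@H](C)CC(=O)O)[C@H](C)[C@@H](OC(C)=O)C[C@]12C | intermediate
37 | 7α-acetoxy-2-hydroxy-4-methylene-3-oxo C15 acid | C=C1C(=O)C(O)C[C@@H]2[C@@](C)(CC[C@@H](C)CC(=O)O)[C@H](C)[C@@H](OC(C)=O)C[C@]12C | intermediate
38 | (5S,7S,8S,9R,10R,13R)-7-acetoxy-2-hydroxy-3-oxo-cis-cleroda-1,4(18)-dien-15-oic acid | C=C1C(=O)C(O)=C[C@@H]2[C@@](C)(CC[C@@H](C)CC(=O)O)[C@H](C)[C@@H](OC(C)=O)C[C@]12C | target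

Total step count: 24. Longest linear sequence: 18 steps (steps 1–5 and 12–24).

Steps most likely to fail

1. Step 14. The silylated enone may lose a proton from C6 faster than it cyclizes, releasing acid that desilylates the terminator. The cascade may also stop after ring B, or the chiral anion may give little enantioface discrimination.
   Fallback (known chemistry), setting out from carbinol 19 and returning at enone 24:
   - MeAlCl2 (CH2Cl2, −78 °C) ionizes the allylic alcohol to the C7–C9 allyl cation. C10 attacks it at C9 and the enol ether captures the C5 cation; this is an allyl-cation polyene cyclization with an enol-ether terminator.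
   - The same Z,Z geometry should give the same relative configuration but no asymmetric induction. The Δ7-alkene 3-ketone F1 and its ring-enantiomeric C13-diastereomer F2 would therefore form together and be separated by chromatography.
   - F1 is epoxidized with DMDO to the 7β,8β-epoxide F3 (either face serves).
   - The trisubstituted epoxide is isomerized to the exocyclic 7β-allylic alcohol F4 (TMSOTf, 2,6-lutidine, then DBU; dilute acid work-up).
   - Dess–Martin oxidation of F4 gives 24.

2. Step 12. The allylbarium species may lose α-regioselectivity or Z geometry, the arene radical anion may attack the enol ether, or the ester may compete with the aldehyde.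
   Fallback, setting out from chloride 8 (with enal 17) and returning at trienone 20:
   - PhSO2Na in DMF gives the Z allyl phenyl sulfone F5.
   - Its α-sulfonyl carbanion (n-BuLi, THF, −78 °C), which is α-selective and keeps the alkene geometry, adds to 17 to give the β-hydroxy sulfone F6.
   - Dess–Martin oxidation gives the β-keto sulfone F7.
   - SmI2 (THF/MeOH, −78 °C) removes the sulfonyl group and delivers 20 without the oxidation of step 13.

3. Step 17. Facial selectivity may be poor if a ring-B conformer other than the assumed one reacts, and 1,4-reduction may compete.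
   Fallback, setting out from enone 25 and returning at alcohol 26: reagent-controlled Corey–Bakshi–Shibata reduction (2-methyl-CBS-oxazaborolidine, enantiomer chosen to deliver hydride to the β face, catecholborane, toluene, −78 °C) replaces substrate control; no new compound is made (F0).

Further compounds
F1 | step 14 | Δ7-alkene 3-ketone methyl ester (5α-CH3, 10α-H, 9β-CH3) | C1C(=O)CC[C@@H]2[C@@](C)(CC[C@@H](C)CC(=O)OC)C(C)=CC[C@]12C
F2 | step 14 | C5,C9,C10-epimeric (ring-enantiomeric) diastereomer of F1 | C1C(=O)CC[C@H]2[C@](C)(CC[C@@H](C)CC(=O)OC)C(C)=CC[C@@]12C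
F3 | step 14 | 7β,8β-epoxide of F1 | C1C(=O)CC[C@@H]2[C@@](C)(CC[C@@H](C)CC(=O)OC)[C@]3(C)O[C@@H]3C[C@]12C
F4 | step 14 | 7β-hydroxy-8(17)-ene 3-ketone methyl ester | C1C(=O)CC[C@@H]2[C@@](C)(CC[C@@H](C)CC(=O)OC)C(=C)[C@H](O)C[C@]12C
F5 | step 12 | tert-butyldimethyl{[(5Z)-6-methyl-7-(phenylsulfonyl)hepta-1,5-dien-2-yl]oxy}silane | C=C(O[Si](C)(C)C(C)(C)C)CC/C=C(C)\CS(=O)(=O)c1ccccc1
F6 | step 12 | β-hydroxy sulfone from F5 and 17 (mixture of diastereomers) | C=C(O[Si](C)(C)C(C)(C)C)CC/C=C(C)\C(C(O)/C(C)=C(C)\CC[C@@H](C)CC(=O)OC)S(=O)(=O)c1ccccc1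
F7 | step 12 | β-keto sulfone (sulfonyl epimers) | C=C(O[Si](C)(C)C(C)(C)C)CC/C=C(C)\C(C(=O)/C(C)=C(C)\CC[C@@H](C)CC(=O)OC)S(=O)(=O)c1ccccc1
F0 | step 17 | none | none
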